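**Plan**

Numbering is labdane-type: C4 = CMe2, C5 = fusion CH, C10 = fusion C–CH3, C8(CH3)=C9, chain C11–C16, then the butenolide. The retrosynthesis cuts C15=C16, C12–C13 and C9–C11 in the chain. In the bicycle it cuts C3–C4 (ring A), C10–CH3 and C10–C1.
Enabling feature: ring B (C5–C10), with its C8 methyl group and an oxygen handle at C9, is the carvone ring. The gem-dimethyl carbon C4 on fusion carbon C5 is carvone's isopropenyl group plus one hydrogen atom. A tertiary C4 radical can therefore be generated next to a C10 arm that ends in an acceptor alkene (C2=C3).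
Forward order: ring B is bought and C10 is alkylated twice. Ring A closes by C3–C4 radical addition, and the activating ester at C2 is erased. C9 becomes an enol triflate, and the chain is joined as C11–C12 (vinyl), C13–C15 (alkenyl iodide), then C16 plus butenolide (phosphonate).
Stereochemistry: C5 comes from (S)-carvone. C10 is set by methylation anti to the isopropenyl group, which leaves the arm and the isopropenyl group cis and fixes the cis fusion (5R,10S). C13=C14 comes from anti hydroalumination–iodination and stereoretentive coupling. C15=C16 (E) comes from the phosphonate olefination.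

Key step: step 3

Assumption: the stereodescriptors of the target place H-5 and the C10 methyl group on the same face (5R,10S, cis-decalin), and the route is built for exactly this isomer.

**Route**

Step 1
Reactants: 1 (S)-(+)-carvone; 2 methyl 2-(bromomethyl)acrylate
Product: 4 methyl 2-{[(1R,6S)-3-methyl-2-oxo-6-(prop-1-en-2-yl)cyclohex-3-en-1-yl]methyl}prop-2-enoate (C10 arm mainly trans to the isopropenyl group), via lithium dienolate 3 (not isolated)
Conditions: LiN(i-Pr)2 (1.05 equiv), THF, −78 °C; then 2, −78 to −40 °C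
Reagents that add atoms: none
Why: Kinetic α′-deprotonation of the enone gives the cross-conjugated dienolate, which is alkylated at C10 by the activated allylic bromide (enolate alkylation, with SN2 and SN2′ leading to the same product), and the new C10 centre is flattened again in step 2, so its configuration is of no consequence.

Step 2
Reactants: 4 methyl 2-{[(1R,6S)-3-methyl-2-oxo-6-(prop-1-en-2-yl)cyclohex-3-en-1-yl]methyl}prop-2-enoate
Product: 6 methyl 2-{[(1S,6R)-1,3-dimethyl-2-oxo-6-(prop-1-en-2-yl)cyclohex-3-en-1-yl]methyl}prop-2-enoate (C10 methyl trans and acrylate arm cis to the isopropenyl group), via lithium enolate 5 (not isolated)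
Conditions: 4 added to LiN(i-Pr)2 (1.05 equiv), THF, −78 °C; then MeI (5 equiv), DMPU, −78 to −30 °C
Reagents that add atoms: iodomethane, CI
Why: In this second kinetic enolate alkylation the C5 isopropenyl group turns pseudoaxial to escape allylic strain with the tetrasubstituted enolate and shields its own face, so MeI should enter anti to it and set C10 as S, while fast deprotonation at −78 °C, the poor acceptor quality of an α-substituted acrylate and the four-membered ring that an internal Michael addition would require protect the arm.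

Step 3
Reactants: 6 methyl 2-{[(1S,6R)-1,3-dimethyl-2-oxo-6-(prop-1-en-2-yl)cyclohex-3-en-1-yl]methyl}prop-2-enoate
Product: 7 methyl (2S,4aR,8aS)-4,4,7,8a-tetramethyl-8-oxo-1,2,3,4,4a,5,8,8a-octahydronaphthalene-2-carboxylate (cis-fused; the 2α-ester epimer is drawn)
Conditions: Fe(acac)3 (30 mol %), PhSiH3 (2.5 equiv), EtOH (0.02 M), 60 °C
Reagents that add atoms: none
Why: An iron hydride formed from Fe(acac)3 and PhSiH3 in EtOH hands a hydrogen atom to the CH2 terminus of the isopropenyl group, which creates the second C4 methyl group and a nucleophilic tertiary radical at C4. This radical adds to the unsubstituted acrylate terminus C3, and the α-ester radical at C2 is reduced by divalent iron and protonated by the solvent with return of trivalent iron; the closest known reaction type is the iron-catalysed hydrogen-atom-transfer reductive olefin coupling in its intramolecular Giese form. Ring A closes in the 6-endo-trig mode, because 5-exo attack at C2 would join two fully substituted carbons and leave an unstabilised primary radical, whereas attack at C3 is polarity matched and gives a stabilised radical. The fusion is inherited rather than made: C5 and C10 are already fixed and the arm and the radical centre are cis on ring B, so only the cis-decalin can form. The one new stereocentre, C2, is set when the ester enolate is protonated from the more open face of the folded bicycle, and it is erased in step 5, so either epimer serves. The step needs hydrogen-atom transfer to the isopropenyl group in preference to the enone and the acrylate, which is secured because the hydride reacts fastest with the electron-rich, unhindered 1,1-disubstituted alkene, and attack of the C4 radical on enone carbon C7 is excluded because it would need a four-membered ring.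

Step 4
Reactants: 7 methyl (2S,4aR,8aS)-4,4,7,8a-tetramethyl-8-oxo-1,2,3,4,4a,5,8,8a-octahydronaphthalene-2-carboxylate
Product: 8 (2S,4aR,8aS)-4,4,7,8a-tetramethyl-8-oxo-1,2,3,4,4a,5,8,8a-octahydronaphthalene-2-carboxylic acid
Conditions: LiOH·H2O, THF/MeOH/H2O, rt; then 1 M HCl
Reagents that add atoms: lithium hydroxide, [Li+].[OH-]
Why: Ester saponification of an unhindered secondary methyl ester, in which C10 is quaternary, C5 is not acidified by the enone, and epimerisation at C2 does not matter.

Step 5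
Reactants: 8 (2S,4aR,8aS)-4,4,7,8a-tetramethyl-8-oxo-1,2,3,4,4a,5,8,8a-octahydronaphthalene-2-carboxylic acid
Product: 10 (4aR,8aS)-2,5,5,8a-tetramethyl-4a,5,6,7,8,8a-hexahydronaphthalen-1(4H)-one (cis-fused enone), via thiohydroxamate ester 9 (not isolated)
Conditions: 1-hydroxypyridine-2(1H)-thione, DCC, 4-(dimethylamino)pyridine (cat.), CH2Cl2, 0 °C to rt, dark; then t-BuSH, hν (tungsten lamp), rt
Reagents that add atoms: none
Why: Barton reductive decarboxylation, in which the thiohydroxamate ester fragments in a radical chain to CO2 and the secondary C2 radical, and this radical takes a hydrogen atom from t-BuSH faster than it can reach the remote enone, so that C2 becomes CH2.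

Step 6
Reactants: 10 (4aR,8aS)-2,5,5,8a-tetramethyl-4a,5,6,7,8,8a-hexahydronaphthalen-1(4H)-one
Product: 12 (4aR,8aS)-2,5,5,8a-tetramethyl-3,4,4a,5,6,7,8,8a-octahydronaphthalen-1-yl trifluoromethanesulfonate, via lithium enolate 11 (not isolated)
Conditions: LiBH(s-Bu)3 (1.1 equiv), THF, −78 °C; then PhNTf2, −78 °C to rt
Reagents that add atoms: N-phenylbis(trifluoromethanesulfonimide), O=S(=O)(N(c1ccccc1)S(=O)(=O)C(F)(F)F)C(F)(F)F
Why: Conjugate reduction with enolate trapping, in which the bulky borohydride attacks C7 (no extra β-substituent, and 1,2-attack at C9 is blocked by quaternary C10) and the regiodefined C8=C9 enolate is O-sulfonylated, as is known for carvone-type enones, with no stereocentre formed.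

Step 7
Reactants: 12 (4aR,8aS)-2,5,5,8a-tetramethyl-3,4,4a,5,6,7,8,8a-octahydronaphthalen-1-yl trifluoromethanesulfonate
Product: 13 (4aR,8aS)-1-ethenyl-2,5,5,8a-tetramethyl-3,4,4a,5,6,7,8,8a-octahydronaphthalene
Conditions: tributyl(vinyl)stannane, Pd(PPh3)4 (5 mol %), LiCl (3 equiv), THF, reflux
Reagents that add atoms: tributyl(vinyl)stannane, C=C[Sn](CCCC)(CCCC)CCCC
Why: Stille coupling of an enol triflate with LiCl as additive, where the small vinyl group is the least demanding partner for C9, which lies between quaternary C10 and the C8 methyl group, in line with the known couplings of 2,6,6-trimethylcyclohexenyl triflate.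

Step 8
Reactants: 14 but-2-yne-1,4-diol
Product: 15 4-{[tert-butyl(dimethyl)silyl]oxy}but-2-yn-1-ol
Conditions: TBSCl (1 equiv), imidazole, 14 (3 equiv), DMF, 0 °C to rt
Reagents that add atoms: tert-butyldimethylsilyl chloride, CC(C)(C)[Si](C)(C)Cl
Why: Statistical monosilylation of a symmetrical diol used in excess, after which the polar diol is washed out with water.

Step 9
Reactants: 15 4-{[tert-butyl(dimethyl)silyl]oxy}but-2-yn-1-ol
Product: 17 (2Z)-4-{[tert-butyl(dimethyl)silyl]oxy}-3-iodobut-2-en-1-ol, via cyclic alkenylaluminate 16 (not isolated)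
Conditions: NaAlH2(OCH2CH2OMe)2, THF, 0 °C to rt; then I2, THF, −78 to 0 °C
Reagents that add atoms: iodine, II
Why: Hydroxyl-directed anti hydroalumination of a propargylic alcohol places aluminium on the distal alkyne carbon in a five-membered chelate, and iodinolysis with retention gives the iodide with I cis to CH2OH, which is the geometry C13=C14 needs.

Step 10
Reactants: 13 (4aR,8aS)-1-ethenyl-2,5,5,8a-tetramethyl-3,4,4a,5,6,7,8,8a-octahydronaphthalene; 17 (2Z)-4-{[tert-butyl(dimethyl)silyl]oxy}-3-iodobut-2-en-1-ol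
Product: 19 (2E)-3-({[tert-butyl(dimethyl)silyl]oxy}methyl)-5-[(4aR,8aS)-2,5,5,8a-tetramethyl-3,4,4a,5,6,7,8,8a-octahydronaphthalen-1-yl]pent-2-en-1-ol, via B-alkyl-9-BBN borane 18 (not isolated)
Conditions: 13, 9-borabicyclo[3.3.1]nonane (9-BBN-H) dimer, THF, 0 °C to rt; then 17, PdCl2(dppf) (5 mol %, dppf = 1,1′-bis(diphenylphosphino)ferrocene), AsPh3 (10 mol %), Cs2CO3, DMF/H2O, rt
Reagents that add atoms: none
Why: 9-BBN-H adds only to the monosubstituted vinyl terminus and leaves the tetrasubstituted C8=C9 alkene alone, and the B-alkyl Suzuki–Miyaura coupling forms C12–C13 with retention at the alkenyl iodide, so that C12 ends up cis to C15.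

Step 11
Reactants: 19 (2E)-3-({[tert-butyl(dimethyl)silyl]oxy}methyl)-5-[(4aR,8aS)-2,5,5,8a-tetramethyl-3,4,4a,5,6,7,8,8a-octahydronaphthalen-1-yl]pent-2-en-1-ol
Product: 20 (2E)-3-({[tert-butyl(dimethyl)silyl]oxy}methyl)-5-[(4aR,8aS)-2,5,5,8a-tetramethyl-3,4,4a,5,6,7,8,8a-octahydronaphthalen-1-yl]pent-2-enal
Conditions: 2,2,6,6-tetramethylpiperidine 1-oxyl (TEMPO, 10 mol %), PhI(OAc)2, CH2Cl2, rt
Reagents that add atoms: none
Why: Oxoammonium-mediated oxidation of a primary allylic alcohol under base-free conditions, a method known to preserve the geometry of trisubstituted enals and to leave silyl ethers and unactivated alkenes untouched.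

Step 12
Reactants: 21 4-methylfuran-2(5H)-one
Product: 22 4-(bromomethyl)furan-2(5H)-one
Conditions: NBS, 2,2′-azobis(2-methylpropionitrile) (cat.), PhCF3, reflux
Reagents that add atoms: N-bromosuccinimide, O=C1CCC(=O)N1Br
Why: Wohl–Ziegler bromination, in which hydrogen abstraction from the C4 methyl group gives an allyl radical conjugated with the lactone carbonyl that takes up bromine at its primary terminus, and any ring-brominated isomer is removed by chromatography.

Step 13
Reactants: 22 4-(bromomethyl)furan-2(5H)-one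
Product: 23 diethyl [(5-oxo-2,5-dihydrofuran-3-yl)methyl]phosphonate
Conditions: P(OEt)3, toluene, 110 °C
Reagents that add atoms: triethyl phosphite, CCOP(OCC)OCC
Why: Michaelis–Arbuzov reaction of a reactive primary allylic bromide, driven by loss of volatile bromoethane.

Step 14
Reactants: 20 (2E)-3-({[tert-butyl(dimethyl)silyl]oxy}methyl)-5-[(4aR,8aS)-2,5,5,8a-tetramethyl-3,4,4a,5,6,7,8,8a-octahydronaphthalen-1-yl]pent-2-enal; 23 diethyl [(5-oxo-2,5-dihydrofuran-3-yl)methyl]phosphonate
Product: 25 4-[(1E,3E)-4-({[tert-butyl(dimethyl)silyl]oxy}methyl)-6-[(4aR,8aS)-2,5,5,8a-tetramethyl-3,4,4a,5,6,7,8,8a-octahydronaphthalen-1-yl]hexa-1,3-dien-1-yl]furan-2(5H)-one, via lithiated phosphonate 24 (not isolated)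
Conditions: 23, LiN(SiMe3)2, THF, −78 °C; then 20, −78 to 0 °C
Reagents that add atoms: none
Why: Vinylogous Horner–Wadsworth–Emmons olefination, analogous to that of 4-phosphonocrotonates, in which the stabilised anion adds reversibly to the enal and only the exocyclic carbon can eliminate phosphate, so the E C15=C16 alkene should result while the weakly basic anion leaves C13=C14 unchanged.

Step 15
Reactants: 25 4-[(1E,3E)-4-({[tert-butyl(dimethyl)silyl]oxy}methyl)-6-[(4aR,8aS)-2,5,5,8a-tetramethyl-3,4,4a,5,6,7,8,8a-octahydronaphthalen-1-yl]hexa-1,3-dien-1-yl]furan-2(5H)-one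
Product: 26 4-[(1E,3E)-4-(hydroxymethyl)-6-[(4aR,8aS)-2,5,5,8a-tetramethyl-3,4,4a,5,6,7,8,8a-octahydronaphthalen-1-yl]hexa-1,3-dien-1-yl]furan-2(5H)-one (CNP0232848.3)
Conditions: HF·pyridine, pyridine, THF, 0 °C to rt
Reagents that add atoms: none
Why: Fluoride-mediated cleavage of a primary silyl ether under buffered, non-basic conditions that spare the butenolide and the triene.

**Compound list**

1 | (S)-(+)-carvone | CC1=CC[C@@H](CC1=O)C(C)=C | starting material
2 | methyl 2-(bromomethyl)acrylate | C=C(CBr)C(=O)OC | starting material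
3 | lithium cross-conjugated dienolate of (S)-carvone | [Li]OC1=C[C@@H](C(C)=C)CC=C1C | intermediate
4 | methyl 2-{[(1R,6S)-3-methyl-2-oxo-6-(prop-1-en-2-yl)cyclohex-3-en-1-yl]methyl}prop-2-enoate | O=C1C(C)=CC[C@H](C(C)=C)[C@H]1CC(=C)C(=O)OC | intermediate
5 | lithium enolate of 4 (C9=C10) | [Li]OC1=C(CC(=C)C(=O)OC)[C@@H](C(C)=C)CC=C1C | intermediate
6 | methyl 2-{[(1S,6R)-1,3-dimethyl-2-oxo-6-(prop-1-en-2-yl)cyclohex-3-en-1-yl]methyl}prop-2-enoate | O=C1C(C)=CC[C@H](C(C)=C)[C@]1(C)CC(=C)C(=O)OC | intermediate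
7 | methyl (2S,4aR,8aS)-4,4,7,8a-tetramethyl-8-oxo-1,2,3,4,4a,5,8,8a-octahydronaphthalene-2-carboxylate | O=C1C(C)=CC[C@@H]2C(C)(C)C[C@H](C(=O)OC)C[C@]12C | intermediate
8 | (2S,4aR,8aS)-4,4,7,8a-tetramethyl-8-oxo-1,2,3,4,4a,5,8,8a-octahydronaphthalene-2-carboxylic acid | O=C1C(C)=CC[C@@H]2C(C)(C)C[C@H](C(=O)O)C[C@]12C | intermediate
9 | 2-thioxopyridin-1(2H)-yl ester of 8 (thiohydroxamate ester) | O=C1C(C)=CC[C@@H]2C(C)(C)C[C@H](C(=O)ON3C=CC=CC3=S)C[C@]12C | intermediate
10 | (4aR,8aS)-2,5,5,8a-tetramethyl-4a,5,6,7,8,8a-hexahydronaphthalen-1(4H)-one | O=C1C(C)=CC[C@@H]2C(C)(C)CCC[C@]12C | intermediate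
11 | lithium C8=C9 enolate from 10 | [Li]OC1=C(C)CC[C@@H]2C(C)(C)CCC[C@]12C | intermediate
12 | (4aR,8aS)-2,5,5,8a-tetramethyl-3,4,4a,5,6,7,8,8a-octahydronaphthalen-1-yl trifluoromethanesulfonate | O=S(=O)(OC1=C(C)CC[C@@H]2C(C)(C)CCC[C@]12C)C(F)(F)F | intermediate
13 | (4aR,8aS)-1-ethenyl-2,5,5,8a-tetramethyl-3,4,4a,5,6,7,8,8a-octahydronaphthalene | C=CC1=C(C)CC[C@@H]2C(C)(C)CCC[C@]12C | intermediate
14 | but-2-yne-1,4-diol | OCC#CCO | starting material
15 | 4-{[tert-butyl(dimethyl)silyl]oxy}but-2-yn-1-ol | OCC#CCO[Si](C)(C)C(C)(C)C | intermediate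
16 | sodium salt of the five-membered cyclic alkenylaluminate from 15 | [Na+].COCCO[Al-]1(OCCOC)OCC=C1CO[Si](C)(C)C(C)(C)C | intermediate
17 | (2Z)-4-{[tert-butyl(dimethyl)silyl]oxy}-3-iodobut-2-en-1-ol | OC/C=C(\I)CO[Si](C)(C)C(C)(C)C | intermediate
18 | 9-{2-[(4aR,8aS)-2,5,5,8a-tetramethyl-3,4,4a,5,6,7,8,8a-octahydronaphthalen-1-yl]ethyl}-9-borabicyclo[3.3.1]nonane | B1(CCC3=C(C)CC[C@@H]4C(C)(C)CCC[C@]34C)C2CCCC1CCC2 | intermediate
19 | (2E)-3-({[tert-butyl(dimethyl)silyl]oxy}methyl)-5-[(4aR,8aS)-2,5,5,8a-tetramethyl-3,4,4a,5,6,7,8,8a-octahydronaphthalen-1-yl]pent-2-en-1-ol | OC/C=C(\CCC1=C(C)CC[C@@H]2C(C)(C)CCC[C@]12C)CO[Si](C)(C)C(C)(C)C | intermediate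
20 | (2E)-3-({[tert-butyl(dimethyl)silyl]oxy}methyl)-5-[(4aR,8aS)-2,5,5,8a-tetramethyl-3,4,4a,5,6,7,8,8a-octahydronaphthalen-1-yl]pent-2-enal | O=C/C=C(\CCC1=C(C)CC[C@@H]2C(C)(C)CCC[C@]12C)CO[Si](C)(C)C(C)(C)C | intermediate
21 | 4-methylfuran-2(5H)-one | CC1=CC(=O)OC1 | starting material
22 | 4-(bromomethyl)furan-2(5H)-one | BrCC1=CC(=O)OC1 | intermediate
23 | diethyl [(5-oxo-2,5-dihydrofuran-3-yl)methyl]phosphonate | CCOP(=O)(CC1=CC(=O)OC1)OCC | intermediate
24 | lithiated phosphonate from 23 | [Li+].CCOP(=O)([CH-]C1=CC(=O)OC1)OCC | intermediate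
25 | tert-butyldimethylsilyl ether of the target | CC1=C(CC/C(=C\C=C\C2=CC(=O)OC2)CO[Si](C)(C)C(C)(C)C)[C@@]2(C)CCCC(C)(C)[C@H]2CC1 | intermediate
26 | 4-[(1E,3E)-4-(hydroxymethyl)-6-[(4aR,8aS)-2,5,5,8a-tetramethyl-3,4,4a,5,6,7,8,8a-octahydronaphthalen-1-yl]hexa-1,3-dien-1-yl]furan-2(5H)-one | CC1=C(CC/C(=C\C=C\C2=CC(=O)OC2)CO)[C@@]2(C)CCCC(C)(C)[C@H]2CC1 | target

**Step count**

Total step count: 15.
Longest linear sequence: 11 steps from (S)-carvone (steps 1–7, 10, 11, 14, 15).

**Steps most likely to fail**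

Step 2. Conjugate addition of the amide base or of the enolate to the acrylate arm, leading to oligomerisation, may overtake C-methylation.

The fallback sets out from 1 and comes back at 6. It carries the arm through both alkylations at the allylic alcohol level, where it is not an acceptor.
- 2-Methylenepropane-1,3-diol is monosilylated (TBSCl, imidazole) to 2-({[tert-butyl(dimethyl)silyl]oxy}methyl)prop-2-en-1-ol F1.
- An Appel reaction (CBr4, PPh3) converts it into {[2-(bromomethyl)prop-2-en-1-yl]oxy}(tert-butyl)dimethylsilane F2.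
- The kinetic enolate of 1 is alkylated by this bromide to (5S,6R)-6-[2-({[tert-butyl(dimethyl)silyl]oxy}methyl)prop-2-en-1-yl]-2-methyl-5-(prop-1-en-2-yl)cyclohex-2-en-1-one F3.
- A second enolisation and MeI, again entering anti to the isopropenyl group, give (5R,6S)-6-[2-({[tert-butyl(dimethyl)silyl]oxy}methyl)prop-2-en-1-yl]-2,6-dimethyl-5-(prop-1-en-2-yl)cyclohex-2-en-1-one F4.
- Bu4NF liberates (5R,6S)-6-[2-(hydroxymethyl)prop-2-en-1-yl]-2,6-dimethyl-5-(prop-1-en-2-yl)cyclohex-2-en-1-one F5.
- MnO2 oxidises it to 2-{[(1S,6R)-1,3-dimethyl-2-oxo-6-(prop-1-en-2-yl)cyclohex-3-en-1-yl]methyl}prop-2-enal F6.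
- Pinnick oxidation (NaClO2, NaH2PO4, 2-methylbut-2-ene) gives 2-{[(1S,6R)-1,3-dimethyl-2-oxo-6-(prop-1-en-2-yl)cyclohex-3-en-1-yl]methyl}prop-2-enoic acid F7.
- Me3SiCHN2 esterifies this acid to 6.

Step 3. A second hydrogen-atom transfer to the tertiary radical (simple reduction of the isopropenyl group), or hydride attack on the enone, may compete with ring closure.

The fallback sets out from 6 and comes back at 7. It makes the same C4 radical by halogen abstraction instead of hydrogen-atom transfer. HBr in AcOH at 0 °C adds in the Markovnikov sense to the only electron-rich alkene, as it does with carvone itself. This gives methyl 2-{[(1S,6S)-6-(2-bromopropan-2-yl)-1,3-dimethyl-2-oxocyclohex-3-en-1-yl]methyl}prop-2-enoate F8. Slow addition of Bu3SnH and 2,2′-azobis(2-methylpropionitrile) in refluxing benzene (tin hydride Giese cyclisation) then closes C3–C4 in the same 6-endo mode.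

Step 7. Transmetalation at the crowded alkenylpalladium centre may be slow, so that hydrolysis or reduction of the triflate overtakes coupling.

The fallback sets out from 10 and comes back at 13. It replaces cross-coupling by carbonyl addition and dehydration.
- LiBH(s-Bu)3 followed by a proton quench gives (4aR,8aS)-2,5,5,8a-tetramethyloctahydronaphthalen-1(2H)-one F9 (epimers at C8).
- CH2=CHMgBr with CeCl3 adds to C9 to give (4aR,8aS)-1-ethenyl-2,5,5,8a-tetramethyldecahydronaphthalen-1-ol F10 (epimers at C8 and C9).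
- Dehydration with methyl N-(triethylammoniosulfonyl)carbamate (Burgess reagent) can remove a hydrogen only from C8, since C10 carries none. It therefore gives the C8=C9 diene 13 and erases both transient centres.

**Further compounds**

F1 | step 2 | 2-({[tert-butyl(dimethyl)silyl]oxy}methyl)prop-2-en-1-ol | OCC(=C)CO[Si](C)(C)C(C)(C)C
F2 | step 2 | {[2-(bromomethyl)prop-2-en-1-yl]oxy}(tert-butyl)dimethylsilane | BrCC(=C)CO[Si](C)(C)C(C)(C)C
F3 | step 2 | (5S,6R)-6-[2-({[tert-butyl(dimethyl)silyl]oxy}methyl)prop-2-en-1-yl]-2-methyl-5-(prop-1-en-2-yl)cyclohex-2-en-1-one | O=C1C(C)=CC[C@H](C(C)=C)[C@H]1CC(=C)CO[Si](C)(C)C(C)(C)C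
F4 | step 2 | (5R,6S)-6-[2-({[tert-butyl(dimethyl)silyl]oxy}methyl)prop-2-en-1-yl]-2,6-dimethyl-5-(prop-1-en-2-yl)cyclohex-2-en-1-one | O=C1C(C)=CC[C@H](C(C)=C)[C@]1(C)CC(=C)CO[Si](C)(C)C(C)(C)C
F5 | step 2 | (5R,6S)-6-[2-(hydroxymethyl)prop-2-en-1-yl]-2,6-dimethyl-5-(prop-1-en-2-yl)cyclohex-2-en-1-one | O=C1C(C)=CC[C@H](C(C)=C)[C@]1(C)CC(=C)CO
F6 | step 2 | 2-{[(1S,6R)-1,3-dimethyl-2-oxo-6-(prop-1-en-2-yl)cyclohex-3-en-1-yl]methyl}prop-2-enal | O=C1C(C)=CC[C@H](C(C)=C)[C@]1(C)CC(=C)C=O
F7 | step 2 | 2-{[(1S,6R)-1,3-dimethyl-2-oxo-6-(prop-1-en-2-yl)cyclohex-3-en-1-yl]methyl}prop-2-enoic acid | O=C1C(C)=CC[C@H](C(C)=C)[C@]1(C)CC(=C)C(=O)O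
F8 | step 3 | methyl 2-{[(1S,6S)-6-(2-bromopropan-2-yl)-1,3-dimethyl-2-oxocyclohex-3-en-1-yl]methyl}prop-2-enoate | O=C1C(C)=CC[C@H](C(C)(C)Br)[C@]1(C)CC(=C)C(=O)OC
F9 | step 7 | (4aR,8aS)-2,5,5,8a-tetramethyloctahydronaphthalen-1(2H)-one (epimers at C8) | O=C1C(C)CC[C@@H]2C(C)(C)CCC[C@]12C
F10 | step 7 | (4aR,8aS)-1-ethenyl-2,5,5,8a-tetramethyldecahydronaphthalen-1-ol (epimers at C8 and C9) | C=CC1(O)C(C)CC[C@@H]2C(C)(C)CCC[C@]12C
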